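The starting complex exchanges its ligands stepwise for the incoming ligand. I have two earlier runs, dusk and noon, and two flasks to call, epsilon and beta.

| flask | starting complex | incoming ligand | temperature | remark | time |
|---|---|---|---|---|---|
| dusk | 0.025 M | 2 equiv | 95 °C | run made earlier |  |
| noon | 0.038 M | 2 equiv | 115 °C | run made earlier |  |
| epsilon | 0.050 M | 2.00 equiv | 110 °C |  | 3.0 h |
| beta | 0.050 M | 2.00 equiv | 120 °C |  | 3.0 h |

- dusk (time / h: complex with one exchanged / %, starting complex / %): 0.250: 24.8, 74.2; 0.667: 44.8, 48.0; 2.00: 63.0, 16.9; 4.00: 58.0, 5.9
- noon (time / min: complex with one exchanged / %, starting complex / %): 8.00: 39.5, 52.7; 20.0: 59.5, 27.8; 50.0: 58.0, 7.8; 120: 46.5, 0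

(each reading ± 1 percentage point)



- which of the two there is more of at the end, epsilon (complex with three exchanged / complex with one exchanged)
- which of the two there is more of at the end, beta (complex with three exchanged / complex with one exchanged)
- final complex with one exchanged, as a percentage of the starting complex charged, in epsilon
- final complex with one exchanged, as a percentage of the starting complex charged, in beta

1. I take the first two exchanges as first order in c(incoming ligand). Two half-lives then matter, one for each complex at the same c(incoming ligand), and in their ratio κ that concentration cancels.

2. Let m be c(starting complex) as a fraction of the charge. Integrating gives c(complex with one exchanged) = (m^κ − m) divided by one minus κ, again as a fraction of the charge.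

3. That curve peaks where c(starting complex)/c(complex with one exchanged) equals κ. Taking dusk's highest reading as the peak gives 0.268, my selectivity factor κ, a reading with its scatter.

4. For noon, hotter than dusk, at 50.0 min, κ gives 58.3%, and the reading is 58.0%. So I carry κ to epsilon and beta.

5. My reckoning puts the peak of complex with one exchanged at 61.7%. Noon is past that ratio by 50.0 min, and epsilon and beta run longer than that, so I expect both asked values below the peak, on the falling side.

6. The forecast gives 45% for epsilon and 41% for beta, “with three-exchanged slightly ahead in both”.

7. Epsilon ends with 41.0% of complex with one exchanged and 35.9% of complex with three exchanged. Beta ends with 36.8% and 43.5%.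

    crystals ⇌ leaving ligand, rate k1*(cs1 - [leaving ligand]) while solid is left; crystals form when [leaving ligand] > cs1 (solubility = 27.0 mM, k = 2.01 h⁻¹)
    starting complex + complex with one exchanged → side product (k = 4.33 M⁻¹ h⁻¹, Ea = 80.0 kJ mol⁻¹)
    complex with one exchanged + incoming ligand → leaving ligand + complex with two exchanged (k = 12.9 M⁻¹ h⁻¹, Ea = 65.0 kJ mol⁻¹)
    starting complex + incoming ligand → leaving ligand + complex with one exchanged (k = 55.0 M⁻¹ h⁻¹, Ea = 59.0 kJ mol⁻¹)
    complex with two exchanged + incoming ligand → leaving ligand + complex with three exchanged (k = 36.8 M⁻¹ h⁻¹, Ea = 95.0 kJ mol⁻¹)
    (constants at 110 °C)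

In epsilon the later exchanges ran on while incoming ligand lasted, 19.8% of its charge free at 1.50 h and 7.6% at 3.00 h, and c(complex with one exchanged) went from 50.8% to 41.0%. In beta the two complexes cross at 2.01 h, earlier than the asked time. With epsilon's final 0.81% of starting complex, κ gives 36.4%, less than the flask holds. In beta's neighbour, stopped at 50 min, 3.40% of starting complex gives 50.6% by κ, and the flask holds 51.3%.

The readings were generated by integration for substances that don't exist, noise included.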